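## Retrosynthetic overview

1. The target comes from its tert-butyl ester / dioxolane ketal by one global acidolysis.
2. The γ-lactone (the only ring) is closed in the key step: the C3–C4 and O1–C5 bonds are made in one flask from the dilithio dianion of a C18 (3S)-3-hydroxy ester and ethyl (S)-lactate triflate. This copies the presumed biogenesis, in which a 3-oxygenated fatty acyl chain is joined at C-2 to a pyruvate-level C3 unit and the C-3 oxygen lactonises onto the C3-unit carboxyl.
3. Stereocentres: C2 by asymmetric hydrogenation of the 3-oxo ester, C3 by chelate-controlled anti alkylation, C4 by SN2 inversion of the lactate carbon.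
4. The 3-oxo ester comes from a Claisen condensation of tert-butyl acetate on a C16 ketal ester, itself made by a copper-catalysed C5 + C11 coupling.

Assumption: the target is the (2S,3S,4S) acid of the given SMILES (alkyl and CO2H cis, CH3 and CO2H trans); oxolane numbering O1, C2 (alkyl), C3 (CO2H), C4 (CH3), C5 (C=O) is used throughout.

## Route

Step 1
Reactants: 1 2-(3-chloropropyl)-2-methyl-1,3-dioxolane; 2 methyl 11-bromoundecanoate
Product: 4 methyl 14-(2-methyl-1,3-dioxolan-2-yl)tetradecanoate, via [3-(2-methyl-1,3-dioxolan-2-yl)propyl]magnesium chloride 3 (not isolated)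
Conditions: 1 (1.3 equiv), Mg, THF, reflux; then 2, Li2CuCl4 (3 mol %), NMP (4 equiv), THF, 0 °C
Reagents that add atoms: none
Why: Kochi-type copper-catalysed sp3–sp3 cross-coupling, in which the primary alkyl Grignard 3 displaces the primary bromide of 2 through an alkylcuprate much faster than it adds to the methyl ester at 0 °C in the presence of NMP, with the ketal inert and no stereocenter involved.

Step 2
Reactants: 4 methyl 14-(2-methyl-1,3-dioxolan-2-yl)tetradecanoate; 5 tert-butyl acetate
Product: 7 tert-butyl 16-(2-methyl-1,3-dioxolan-2-yl)-3-oxohexadecanoate, via tert-butyl acetate lithium enolate 6 (not isolated)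
Conditions: 5 (3.0 equiv), LiN(iPr)2 (3.1 equiv, commercial solution), THF, −78 °C; then 4, −78 → −30 °C; AcOH quench
Reagents that add atoms: none
Why: Crossed Claisen condensation, in which the lithium enolate 6 of the hindered, non-self-condensing tert-butyl ester acylates on the unhindered methyl ester of 4 and the β-keto ester stays as its enolate until the acidic quench (no over-addition), the ketal being inert to base and no stereocenter being formed.

Step 3
Reactants: 7 tert-butyl 16-(2-methyl-1,3-dioxolan-2-yl)-3-oxohexadecanoate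
Product: 8 tert-butyl (3S)-3-hydroxy-16-(2-methyl-1,3-dioxolan-2-yl)hexadecanoate
Conditions: H2 (10 bar), [RuCl2((S)-BINAP)]2·NEt3 (0.5 mol %), EtOH, 50 °C
Reagents that add atoms: none
Why: Noyori asymmetric hydrogenation, in which the β-keto ester chelates divalent ruthenium through both carbonyl oxygens and the (S)-BINAP ligand directs hydride to the ketone face that gives the (3S)-carbinol (typically ≥97% ee for long-chain 3-oxo esters), while the non-chelating ketal and the tert-butyl ester are untouched in the amine-buffered medium.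

Step 4
Reactants: 9 ethyl (S)-lactate
Product: 10 ethyl (2S)-2-[(trifluoromethylsulfonyl)oxy]propanoate
Conditions: Tf2O (1.05 equiv), 2,6-lutidine (1.1 equiv), CH2Cl2, −20 → 0 °C; short silica plug, used at once
Reagents that add atoms: trifluoromethanesulfonic anhydride, O=S(=O)(OS(=O)(=O)C(F)(F)F)C(F)(F)F
Why: O-Triflation of a secondary alcohol with a hindered pyridine base, in which only the O–H bond reacts so the (S) configuration of the lactate carbon is retained and the non-nucleophilic base avoids displacement or racemisation of the reactive triflate.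

Step 5
Reactants: 8 tert-butyl (3S)-3-hydroxy-16-(2-methyl-1,3-dioxolan-2-yl)hexadecanoate; 10 ethyl (2S)-2-[(trifluoromethylsulfonyl)oxy]propanoate
Product: 13 tert-butyl (2S,3S,4S)-4-methyl-2-[13-(2-methyl-1,3-dioxolan-2-yl)tridecyl]-5-oxooxolane-3-carboxylate, via dilithium alkoxide enolate 11 (not isolated), via open-chain lithium alkoxide 12 (not isolated)
Conditions: LiN(iPr)2 (2.2 equiv, commercial solution), THF, −78 → −20 °C; 10 (1.4 equiv), −78 → −20 °C; AcOH quench; then PPTS (10 mol %), CH2Cl2, rt
Reagents that add atoms: none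
Why: Proposed new method: a Fráter–Seebach alkylation whose electrophile is a secondary α-triflyloxy ester and whose product lactonises in the same flask — the lithium-chelated dianion 11 is attacked at its enolate carbon on the face opposite the alkyl chain of the six-membered chelate (1,2-induction, giving the anti array that becomes the 2,3-cis lactone, 3S), the triflate-bearing carbon of 10 is inverted in the SN2 step (S-lactate giving 4S, methyl trans to the ester), and the γ-alkoxide of 12 then closes the five-membered ring on the ethyl ester by acyl substitution with loss of ethoxide (completed by PPTS), the hindered tert-butyl ester being β to the oxygen and unable to compete; the closest known reaction types are Fráter–Seebach alkylations with alkyl halides and the stereospecific inverting displacement of chiral 2-triflyloxy esters by lithium ester and imide enolates.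

Step 6
Reactants: 13 tert-butyl (2S,3S,4S)-4-methyl-2-[13-(2-methyl-1,3-dioxolan-2-yl)tridecyl]-5-oxooxolane-3-carboxylate
Product: 14 (2S,3S,4S)-4-methyl-5-oxo-2-(14-oxopentadecyl)oxolane-3-carboxylic acid
Conditions: TFA/CH2Cl2/H2O (10:10:1), 0 °C → rt
Reagents that add atoms: water, O
Why: Acidolysis, in which the tert-butyl ester is cleaved through the tert-butyl cation (lost as isobutene) and the dioxolane is hydrolysed to the methyl ketone, while the γ-lactone is stable to aqueous acid and, with no base present, none of the three stereocenters can epimerise.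

## Compound list

1 | 2-(3-chloropropyl)-2-methyl-1,3-dioxolane | CC1(CCCCl)OCCO1 | starting material
2 | methyl 11-bromoundecanoate | COC(=O)CCCCCCCCCCBr | starting material
3 | [3-(2-methyl-1,3-dioxolan-2-yl)propyl]magnesium chloride | CC1(CCC[Mg]Cl)OCCO1 | intermediate
4 | methyl 14-(2-methyl-1,3-dioxolan-2-yl)tetradecanoate | COC(=O)CCCCCCCCCCCCCC1(C)OCCO1 | intermediate
5 | tert-butyl acetate | CC(=O)OC(C)(C)C | starting material
6 | lithium enolate of tert-butyl acetate | C=C(O[Li])OC(C)(C)C | intermediate
7 | tert-butyl 16-(2-methyl-1,3-dioxolan-2-yl)-3-oxohexadecanoate | CC(C)(C)OC(=O)CC(=O)CCCCCCCCCCCCCC1(C)OCCO1 | intermediate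
8 | tert-butyl (3S)-3-hydroxy-16-(2-methyl-1,3-dioxolan-2-yl)hexadecanoate | CC(C)(C)OC(=O)C[C@@H](O)CCCCCCCCCCCCCC1(C)OCCO1 | intermediate
9 | ethyl (S)-lactate | CCOC(=O)[C@H](C)O | starting material
10 | ethyl (2S)-2-[(trifluoromethylsulfonyl)oxy]propanoate | CCOC(=O)[C@H](C)OS(=O)(=O)C(F)(F)F | intermediate
11 | dilithium alkoxide enolate of 8 (chelated, enolate O–Li cis to C-3) | [Li]O/C(OC(C)(C)C)=C\[C@@H](O[Li])CCCCCCCCCCCCCC1(C)OCCO1 | intermediate
12 | lithium alkoxide of 1-tert-butyl 4-ethyl (2S,3S)-2-[(1S)-1-hydroxy-14-(2-methyl-1,3-dioxolan-2-yl)tetradecyl]-3-methylbutanedioate | CCOC(=O)[C@@H](C)[C@H](C(=O)OC(C)(C)C)[C@@H](O[Li])CCCCCCCCCCCCCC1(C)OCCO1 | intermediate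
13 | tert-butyl (2S,3S,4S)-4-methyl-2-[13-(2-methyl-1,3-dioxolan-2-yl)tridecyl]-5-oxooxolane-3-carboxylate | CC1(CCCCCCCCCCCCC[C@@H]2OC(=O)[C@@H](C)[C@@H]2C(=O)OC(C)(C)C)OCCO1 | intermediate
14 | (2S,3S,4S)-4-methyl-5-oxo-2-(14-oxopentadecyl)oxolane-3-carboxylic acid | CC(=O)CCCCCCCCCCCCC[C@@H]1OC(=O)[C@@H](C)[C@@H]1C(=O)O | target

## Step count and risks

Total step count: 6. Longest linear sequence: 5 steps (1, 2, 3, 5, 6); step 4 is a one-step side branch.

**Most likely to fail, first: step 5.** The basic dianion may eliminate triflic acid from 10, O-alkylate, or react sluggishly in a mismatched pairing, and liberated ethoxide could epimerise C3 or C4. The fallback sets out from 8 and comes back at 13, replacing the lactate triflate by a proven primary electrophile and adding the methyl group last.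
- Classical Fráter–Seebach allylation of 8 (LiN(iPr)2, allyl bromide, THF/DMPU, −78 → −20 °C, through dianion 11) gives tert-butyl (2S,3S)-3-hydroxy-16-(2-methyl-1,3-dioxolan-2-yl)-2-(prop-2-en-1-yl)hexadecanoate F1.
- Ozonolysis (O3, CH2Cl2/MeOH, −78 °C; PPh3) gives the lactol tert-butyl (2S,3S)-5-hydroxy-2-[13-(2-methyl-1,3-dioxolan-2-yl)tridecyl]oxolane-3-carboxylate F2.
- Oxidation (TEMPO cat., PhI(OAc)2, CH2Cl2) gives the cis lactone tert-butyl (2S,3S)-2-[13-(2-methyl-1,3-dioxolan-2-yl)tridecyl]-5-oxooxolane-3-carboxylate F3.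
- Deprotonation with LiN(SiMe3)2 (THF, −78 °C) gives the lithium lactone enolate of F3 F4, which is methylated by MeI on the face anti to the C3 ester and so returns to 13.

**Second: step 1.** The Grignard reagent may add to the methyl ester or homocouple. The fallback sets out from 1 and 2 and comes back at 4, swapping the sp3–sp3 coupling for olefination and hydrogenation.
- 1 with PPh3 (MeCN, reflux, sealed) gives [3-(2-methyl-1,3-dioxolan-2-yl)propyl]triphenylphosphonium chloride F5.
- NaN(SiMe3)2 (THF, −78 °C) converts it into [3-(2-methyl-1,3-dioxolan-2-yl)propylidene]triphenylphosphorane F6.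
- Kornblum oxidation of 2 (DMSO, NaHCO3, 120 °C) gives methyl 11-oxoundecanoate F7.
- Wittig reaction of F6 with F7 gives methyl (11Z)-14-(2-methyl-1,3-dioxolan-2-yl)tetradec-11-enoate F8, and hydrogenation (H2, Pd/C, EtOAc) returns to 4.

**Third: step 3.** Traces of acid in the alcoholic hydrogenation medium may exchange or remove the ketal, and the catalyst is air-sensitive. The fallback sets out from 4 (with enolate 6) and comes back at 8, making the carbinol by C–C bond formation instead of reduction.
- iBu2AlH (CH2Cl2, −78 °C) reduces 4 to 14-(2-methyl-1,3-dioxolan-2-yl)tetradecanal F9.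
- Enolate 6 is silylated with Me3SiCl to 1-tert-butoxy-1-(trimethylsilyloxy)ethene F10.
- An enantioselective Mukaiyama acetate aldol of F9 with F10 gives tert-butyl (3S)-16-(2-methyl-1,3-dioxolan-2-yl)-3-[(trimethylsilyl)oxy]hexadecanoate F11. The catalyst is Ti(OiPr)4 with a BINOL-derived tridentate Schiff-base ligand (the enantiomer that gives the 3S adduct) and 3,5-di-tert-butylsalicylic acid, in Et2O at 0 °C.
- Bu4NF (THF, 0 °C) returns to 8.

## Further compounds

F1 | step 5 | tert-butyl (2S,3S)-3-hydroxy-16-(2-methyl-1,3-dioxolan-2-yl)-2-(prop-2-en-1-yl)hexadecanoate | C=CC[C@H](C(=O)OC(C)(C)C)[C@@H](O)CCCCCCCCCCCCCC1(C)OCCO1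
F2 | step 5 | tert-butyl (2S,3S)-5-hydroxy-2-[13-(2-methyl-1,3-dioxolan-2-yl)tridecyl]oxolane-3-carboxylate (anomer mixture) | CC1(CCCCCCCCCCCCC[C@@H]2OC(O)C[C@@H]2C(=O)OC(C)(C)C)OCCO1
F3 | step 5 | tert-butyl (2S,3S)-2-[13-(2-methyl-1,3-dioxolan-2-yl)tridecyl]-5-oxooxolane-3-carboxylate | CC1(CCCCCCCCCCCCC[C@@H]2OC(=O)C[C@@H]2C(=O)OC(C)(C)C)OCCO1
F4 | step 5 | lithium lactone enolate of F3 | CC1(CCCCCCCCCCCCC[C@@H]2OC(O[Li])=C[C@@H]2C(=O)OC(C)(C)C)OCCO1
F5 | step 1 | [3-(2-methyl-1,3-dioxolan-2-yl)propyl]triphenylphosphonium chloride | CC1(CCC[P+](c2ccccc2)(c2ccccc2)c2ccccc2)OCCO1.[Cl-]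
F6 | step 1 | [3-(2-methyl-1,3-dioxolan-2-yl)propylidene]triphenylphosphorane | CC1(CCC=P(c2ccccc2)(c2ccccc2)c2ccccc2)OCCO1
F7 | step 1 | methyl 11-oxoundecanoate | COC(=O)CCCCCCCCCC=O
F8 | step 1 | methyl (11Z)-14-(2-methyl-1,3-dioxolan-2-yl)tetradec-11-enoate | COC(=O)CCCCCCCCC/C=C\CCC1(C)OCCO1
F9 | step 3 | 14-(2-methyl-1,3-dioxolan-2-yl)tetradecanal | CC1(CCCCCCCCCCCCCC=O)OCCO1
F10 | step 3 | 1-tert-butoxy-1-(trimethylsilyloxy)ethene | C=C(O[Si](C)(C)C)OC(C)(C)C
F11 | step 3 | tert-butyl (3S)-16-(2-methyl-1,3-dioxolan-2-yl)-3-[(trimethylsilyl)oxy]hexadecanoate | CC(C)(C)OC(=O)C[C@@H](O[Si](C)(C)C)CCCCCCCCCCCCCC1(C)OCCO1
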